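**Retrosynthetic overview**
1. The target comes from hydrogenolysis of two phenolic benzyl ethers, preceded by a single LiBH4 operation that turns both the acyl-oxazolidinone and the C3 methyl ester into the two CH2OH groups.
2. The side-chain C–C bond and its two stereocentres come from an Evans syn-aldol between dihydrobenzofuran-5-carbaldehyde 10 and arylacetyl-oxazolidinone 14.
3. The dihydrofuran ring comes from oxidative ring contraction of (S)-flavanone 6: the six-membered pyranone ring O1–C2–C3–C4–C4a–C8a loses C4, which becomes the exocyclic ester carbon, as C4a shifts from C4 to C3.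
4. The enabling feature is the C4 ketone of the chroman-4-one ring, flanked by the enolisable C3 methylene and by the electron-rich aryl carbon C4a that sits ortho to the ring oxygen O1.
5. Ring order: the pyranone ring is built flat (chromone 4), made chiral at C2 by asymmetric conjugate arylation (6), then contracted to the dihydrofuran (9); no further ring is formed.

Key step: step 4

Assumption: compounds 1, 5, 11, 12 and (R)-t-BuPyOx are taken as commercially available; the (R)-ligand is chosen because the (S)-ligand is known to give (R)-flavanones.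

**Step 1**
Reactants: 1 1-(2-hydroxy-3-methoxyphenyl)ethan-1-one
Product: 2 1-(5-bromo-2-hydroxy-3-methoxyphenyl)ethan-1-one
Conditions: NBS (1.05 equiv), MeCN, 0 °C → rt
Reagents that add atoms: N-bromosuccinimide, O=C1CCC(=O)N1Br
Why: Electrophilic aromatic bromination goes para to the free phenol (C5), the position also meta to the acetyl group, while both ortho positions of the phenol are blocked.

**Step 2**
Reactants: 2 1-(5-bromo-2-hydroxy-3-methoxyphenyl)ethan-1-one
Product: 4 6-bromo-8-methoxy-4H-chromen-4-one, via enaminone 3 (not isolated)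
Conditions: Me2NCH(OMe)2, toluene, 100 °C; then conc. HCl, CH2Cl2, 40 °C
Reagents that add atoms: N,N-dimethylformamide dimethyl acetal, COC(OC)N(C)C
Why: Enaminone formation at the acetyl methyl group followed by acid-promoted addition–elimination of the phenol with loss of dimethylamine is the standard chromone synthesis.

**Step 3**
Reactants: 4 6-bromo-8-methoxy-4H-chromen-4-one; 5 [4-(benzyloxy)-3-methoxyphenyl]boronic acid
Product: 6 (2S)-2-[4-(benzyloxy)-3-methoxyphenyl]-6-bromo-8-methoxychroman-4-one
Conditions: Pd(OCOCF3)2 (5 mol%), (R)-t-BuPyOx (6 mol%), NH4PF6 (30 mol%), H2O (5 equiv), 5 (2 equiv), ClCH2CH2Cl, 60 °C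
Reagents that add atoms: none
Why: Pd(II)/pyridine-oxazoline-catalysed asymmetric conjugate addition of an arylboronic acid to a chromone dearomatises the flat benzopyranone and sets C2 (S) by catalyst control, and the aryl bromide should survive because no base or Pd(0) source is present.

**Step 4**
Reactants: 6 (2S)-2-[4-(benzyloxy)-3-methoxyphenyl]-6-bromo-8-methoxychroman-4-one
Product: 9 methyl (2S,3S)-2-[4-(benzyloxy)-3-methoxyphenyl]-5-bromo-7-methoxy-2,3-dihydrobenzofuran-3-carboxylate, via enol ether 7 (not isolated), via orthoester 8 (not isolated)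
Conditions: PhI(OAc)2 (1.3 equiv), conc. H2SO4 (cat.), HC(OMe)3, rt; then dilute aqueous acid work-up
Reagents that add atoms: trimethyl orthoformate, COC(OC)OC; water, O
Why: Acid and orthoformate convert ketone 6 into enol ether 7, which the electrophilic iodine(III) species attacks at C3 anti to the pseudo-equatorial C2 aryl group while methanol caps C4 as a ketal; the C4–C4a bond, antiperiplanar to the equatorial C3–I bond, then shifts C4a from C4 to C3 with loss of iodobenzene to give orthoester 8, which is hydrolysed to ester 9 on work-up. The closest known reaction is the hypervalent-iodine (or thallium(III)) oxidative ring contraction of flavanones to methyl trans-2-aryl-2,3-dihydrobenzofuran-3-carboxylates, a semipinacol/quasi-Favorskii-type 1,2-aryl migration. The five-membered ring is not closed from an open chain: it arises by contraction of the pyranone ring, the new C3–C3a bond forming by ipso attack of C4a on C3 through a bridged phenonium (3-exo-tet type) while C4 is expelled as the carboxylate carbon. C2 is untouched and stays S; the new centre C3 is set by substrate control, since anti iodination followed by inversion at C3 during the shift places the ester trans to the aryl group, which is also the thermodynamically preferred arrangement of this epimerisable centre. The step needs A-ring migration to win over dehydrogenation to the flavone and over a 2,3-shift of the electron-rich B ring; in-situ ketalisation at C4, the ring oxygen ortho to the migrating carbon and the antiperiplanar geometry secure this, and the benzyl ether and aryl bromide are inert to the oxidant.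

**Step 5**
Reactants: 9 methyl (2S,3S)-2-[4-(benzyloxy)-3-methoxyphenyl]-5-bromo-7-methoxy-2,3-dihydrobenzofuran-3-carboxylate
Product: 10 methyl (2S,3S)-2-[4-(benzyloxy)-3-methoxyphenyl]-5-formyl-7-methoxy-2,3-dihydrobenzofuran-3-carboxylate
Conditions: Pd(OAc)2 (1 mol%), BuPAd2 (cataCXium A, 3 mol%), CO/H2 (1:1, 5 bar), TMEDA (0.75 equiv), toluene, 100 °C
Reagents that add atoms: carbon monoxide, [C-]#[O+]
Why: Palladium-catalysed reductive carbonylation of an aryl bromide (oxidative addition, CO insertion, hydrogenolysis of the acyl–Pd bond) tolerates the ester and benzyl ether, and C3, the only epimerisable centre, already holds its thermodynamically preferred trans arrangement.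

**Step 6**
Reactants: 11 2-[4-(benzyloxy)-3-methoxyphenyl]acetic acid; 12 (4S)-4-benzyloxazolidin-2-one
Product: 14 (4S)-4-benzyl-3-{2-[4-(benzyloxy)-3-methoxyphenyl]acetyl}oxazolidin-2-one, via pivalic mixed anhydride 13 (not isolated)
Conditions: PivCl, Et3N, THF, −20 °C; then 12, LiCl, −20 °C → rt
Reagents that add atoms: none
Why: N-acylation of the Evans auxiliary through the pivalic mixed anhydride under LiCl/Et3N activation forms no stereocentre and avoids strong base on the acidic arylacetyl unit.

**Step 7**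
Reactants: 14 (4S)-4-benzyl-3-{2-[4-(benzyloxy)-3-methoxyphenyl]acetyl}oxazolidin-2-one; 10 methyl (2S,3S)-2-[4-(benzyloxy)-3-methoxyphenyl]-5-formyl-7-methoxy-2,3-dihydrobenzofuran-3-carboxylate
Product: 16 methyl (2S,3S)-2-[4-(benzyloxy)-3-methoxyphenyl]-5-{(1S,2S)-3-[(4S)-4-benzyl-2-oxooxazolidin-3-yl]-2-[4-(benzyloxy)-3-methoxyphenyl]-1-hydroxy-3-oxopropyl}-7-methoxy-2,3-dihydrobenzofuran-3-carboxylate, via boron Z-enolate 15 (not isolated)
Conditions: 14 (1.2 equiv), n-Bu2BOTf (1.3 equiv), i-Pr2NEt (1.5 equiv), CH2Cl2, −78 → 0 °C; then 10, −78 → 0 °C; pH 7 buffer, MeOH, 30% H2O2, 0 °C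
Reagents that add atoms: none
Why: In this Evans syn-aldol the Z-boron enolate reacts through a chair Zimmerman–Traxler transition state with the auxiliary benzyl group shielding one enolate face, so the C–C bond and both side-chain centres (1S,2S in the adduct) are set by reagent control, independent of the remote ring stereocentres.

**Step 8**
Reactants: 16 methyl (2S,3S)-2-[4-(benzyloxy)-3-methoxyphenyl]-5-{(1S,2S)-3-[(4S)-4-benzyl-2-oxooxazolidin-3-yl]-2-[4-(benzyloxy)-3-methoxyphenyl]-1-hydroxy-3-oxopropyl}-7-methoxy-2,3-dihydrobenzofuran-3-carboxylate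
Product: 17 (1S,2R)-1-{(2S,3R)-2-[4-(benzyloxy)-3-methoxyphenyl]-3-(hydroxymethyl)-7-methoxy-2,3-dihydrobenzofuran-5-yl}-2-[4-(benzyloxy)-3-methoxyphenyl]propane-1,3-diol
Conditions: LiBH4 (6 equiv), MeOH (6 equiv), THF, 0 °C → rt; aq. NH4Cl
Reagents that add atoms: none
Why: LiBH4/MeOH reductively cleaves the N-acyl oxazolidinone and reduces the methyl ester in one operation, unveiling both primary alcohols without touching any stereocentre (the descriptors at ring C3 and at the side-chain C2 change from S to R only through CIP priorities).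

**Step 9**
Reactants: 17 (1S,2R)-1-{(2S,3R)-2-[4-(benzyloxy)-3-methoxyphenyl]-3-(hydroxymethyl)-7-methoxy-2,3-dihydrobenzofuran-5-yl}-2-[4-(benzyloxy)-3-methoxyphenyl]propane-1,3-diol
Product: 18 4-[(2S,3R)-5-[(1S,2R)-1,3-dihydroxy-2-(4-hydroxy-3-methoxyphenyl)propyl]-3-(hydroxymethyl)-7-methoxy-2,3-dihydrobenzofuran-2-yl]-2-methoxyphenol
Conditions: H2 (1 atm), 10% Pd/C, EtOAc–MeOH, rt, stopped at complete debenzylation
Reagents that add atoms: none
Why: Heterogeneous hydrogenolysis cleaves the two aryl benzyl ethers much faster than the benzylic C–O bonds of the carbinol and of the dihydrofuran under neutral conditions at room temperature.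

**Compound list**
1 | 1-(2-hydroxy-3-methoxyphenyl)ethan-1-one | COc1cccc(C(C)=O)c1O | starting material
2 | 1-(5-bromo-2-hydroxy-3-methoxyphenyl)ethan-1-one | COc1cc(Br)cc(C(C)=O)c1O | intermediate
3 | (E)-1-(5-bromo-2-hydroxy-3-methoxyphenyl)-3-(dimethylamino)prop-2-en-1-one | COc1cc(Br)cc(C(=O)/C=C/N(C)C)c1O | intermediate
4 | 6-bromo-8-methoxy-4H-chromen-4-one | COc1cc(Br)cc2c1OC=CC2=O | intermediate
5 | [4-(benzyloxy)-3-methoxyphenyl]boronic acid | COc1cc(B(O)O)ccc1OCc1ccccc1 | starting material
6 | (2S)-2-[4-(benzyloxy)-3-methoxyphenyl]-6-bromo-8-methoxychroman-4-one | COc1cc([C@H]2Oc3c(OC)cc(Br)cc3C(=O)C2)ccc1OCc1ccccc1 | intermediate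
7 | (2S)-2-[4-(benzyloxy)-3-methoxyphenyl]-6-bromo-4,8-dimethoxy-2H-chromene | COc1cc([C@H]2Oc3c(OC)cc(Br)cc3C(OC)=C2)ccc1OCc1ccccc1 | intermediate
8 | (2S,3S)-2-[4-(benzyloxy)-3-methoxyphenyl]-5-bromo-7-methoxy-3-(trimethoxymethyl)-2,3-dihydrobenzofuran (trans) | COc1cc([C@H]2Oc3c(OC)cc(Br)cc3[C@@H]2C(OC)(OC)OC)ccc1OCc1ccccc1 | intermediate
9 | methyl (2S,3S)-2-[4-(benzyloxy)-3-methoxyphenyl]-5-bromo-7-methoxy-2,3-dihydrobenzofuran-3-carboxylate (trans) | COc1cc([C@H]2Oc3c(OC)cc(Br)cc3[C@@H]2C(=O)OC)ccc1OCc1ccccc1 | intermediate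
10 | methyl (2S,3S)-2-[4-(benzyloxy)-3-methoxyphenyl]-5-formyl-7-methoxy-2,3-dihydrobenzofuran-3-carboxylate (trans) | COc1cc([C@H]2Oc3c(OC)cc(C=O)cc3[C@@H]2C(=O)OC)ccc1OCc1ccccc1 | intermediate
11 | 2-[4-(benzyloxy)-3-methoxyphenyl]acetic acid | COc1cc(CC(=O)O)ccc1OCc1ccccc1 | starting material
12 | (4S)-4-benzyloxazolidin-2-one | O=C1N[C@@H](Cc2ccccc2)CO1 | starting material
13 | 2-[4-(benzyloxy)-3-methoxyphenyl]acetic pivalic anhydride | COc1cc(CC(=O)OC(=O)C(C)(C)C)ccc1OCc1ccccc1 | intermediate
14 | (4S)-4-benzyl-3-{2-[4-(benzyloxy)-3-methoxyphenyl]acetyl}oxazolidin-2-one | COc1cc(CC(=O)N2C(=O)OC[C@@H]2Cc2ccccc2)ccc1OCc1ccccc1 | intermediate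
15 | (Z)-dibutylboron enolate of 14 (O–B and aryl cis on the enolate double bond) | CCCCB(CCCC)O/C(=C\c1ccc(OCc2ccccc2)c(OC)c1)N1C(=O)OC[C@@H]1Cc1ccccc1 | intermediate
16 | methyl (2S,3S)-2-[4-(benzyloxy)-3-methoxyphenyl]-5-{(1S,2S)-3-[(4S)-4-benzyl-2-oxooxazolidin-3-yl]-2-[4-(benzyloxy)-3-methoxyphenyl]-1-hydroxy-3-oxopropyl}-7-methoxy-2,3-dihydrobenzofuran-3-carboxylate | COc1cc([C@H]2Oc3c(OC)cc([C@@H](O)[C@@H](C(=O)N5C(=O)OC[C@@H]5Cc5ccccc5)c4ccc(OCc5ccccc5)c(OC)c4)cc3[C@@H]2C(=O)OC)ccc1OCc1ccccc1 | intermediate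
17 | (1S,2R)-1-{(2S,3R)-2-[4-(benzyloxy)-3-methoxyphenyl]-3-(hydroxymethyl)-7-methoxy-2,3-dihydrobenzofuran-5-yl}-2-[4-(benzyloxy)-3-methoxyphenyl]propane-1,3-diol | COc1cc([C@H]2Oc3c(OC)cc([C@@H](O)[C@@H](CO)c4ccc(OCc5ccccc5)c(OC)c4)cc3[C@@H]2CO)ccc1OCc1ccccc1 | intermediate
18 | 4-[(2S,3R)-5-[(1S,2R)-1,3-dihydroxy-2-(4-hydroxy-3-methoxyphenyl)propyl]-3-(hydroxymethyl)-7-methoxy-2,3-dihydrobenzofuran-2-yl]-2-methoxyphenol (CNP0294468.1) | COc1cc([C@H]2Oc3c(OC)cc([C@@H](O)[C@@H](CO)c4ccc(O)c(OC)c4)cc3[C@@H]2CO)ccc1O | target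

**Totals**
Total step count: 9 (steps 1–5 and 7–9 linear, step 6 on the side branch).
Longest linear sequence: 8 steps (1 → 2 → 4 → 6 → 9 → 10 → 16 → 17 → 18).

**Steps most likely to fail**

Step 4. Dehydrogenation to the flavone, a competing 2,3-shift of the electron-rich B ring, or acid-induced opening of the pyranone with loss of C2 integrity may divert the contraction. The fallback sets out from 6 and returns at 9, keeping a ring contraction but by a carbene route. Heating 6 with DMF dimethyl acetal would give the 3-(dimethylaminomethylene)flavanone F1. Diazo transfer with tosyl azide (cycloaddition–cycloreversion on the enaminone, CH2Cl2, rt) would give the 3-diazoflavanone F2. Irradiation (365–400 nm) in methanol should trigger a Wolff rearrangement in which C4a migrates from C4 to the carbene carbon C3, and methanol traps the ring-contracted ketene. Brief treatment with catalytic DBU should equilibrate the C3 epimers to the trans ester 9.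

Step 5. Under amine base at 100 °C the acidic C3–H may allow retro-oxa-Michael opening of the dihydrofuran, and hydrodebromination may compete with CO insertion. The fallback sets out from 9 and returns at 10. Base-free Stille coupling with tributyl(vinyl)stannane (Pd(PPh3)4, toluene, 100 °C) would give the 5-vinyl ester F3. Lemieux–Johnson cleavage (OsO4 cat., NaIO4, 2,6-lutidine, dioxane–water, rt) would then deliver aldehyde 10.

Step 8. Retro-aldol cleavage of the lithium aldolate before hydride delivery, endocyclic attack on the oxazolidinone, or incomplete reduction of the hindered ester may intervene. The fallback sets out from 16 and returns at 17. Silylation (TESOTf, 2,6-lutidine, CH2Cl2, −78 °C) would give the triethylsilyl ether F4, which cannot undergo retro-aldol. LiBH4/MeOH in THF should then reduce imide and ester to the silyl-protected diol F5. TBAF (THF, 0 °C) would free the carbinol to give 17.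

**Further compounds**
F1 | step 4 | (2R,E)-2-[4-(benzyloxy)-3-methoxyphenyl]-6-bromo-3-[(dimethylamino)methylene]-8-methoxychroman-4-one (C2 geometry as in 6; descriptor changes by CIP only) | COc1cc([C@H]2Oc3c(OC)cc(Br)cc3C(=O)/C2=C/N(C)C)ccc1OCc1ccccc1
F2 | step 4 | (2R)-2-[4-(benzyloxy)-3-methoxyphenyl]-6-bromo-3-diazo-8-methoxychroman-4-one (C2 geometry as in 6) | COc1cc([C@H]2Oc3c(OC)cc(Br)cc3C(=O)C2=[N+]=[N-])ccc1OCc1ccccc1
F3 | step 5 | methyl (2S,3S)-2-[4-(benzyloxy)-3-methoxyphenyl]-7-methoxy-5-vinyl-2,3-dihydrobenzofuran-3-carboxylate | COc1cc([C@H]2Oc3c(OC)cc(C=C)cc3[C@@H]2C(=O)OC)ccc1OCc1ccccc1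
F4 | step 8 | methyl (2S,3S)-2-[4-(benzyloxy)-3-methoxyphenyl]-5-{(1S,2S)-3-[(4S)-4-benzyl-2-oxooxazolidin-3-yl]-2-[4-(benzyloxy)-3-methoxyphenyl]-3-oxo-1-[(triethylsilyl)oxy]propyl}-7-methoxy-2,3-dihydrobenzofuran-3-carboxylate | COc1cc([C@H]2Oc3c(OC)cc([C@@H](O[Si](CC)(CC)CC)[C@@H](C(=O)N5C(=O)OC[C@@H]5Cc5ccccc5)c4ccc(OCc5ccccc5)c(OC)c4)cc3[C@@H]2C(=O)OC)ccc1OCc1ccccc1
F5 | step 8 | [(2S,3R)-2-[4-(benzyloxy)-3-methoxyphenyl]-5-{(1S,2R)-2-[4-(benzyloxy)-3-methoxyphenyl]-3-hydroxy-1-[(triethylsilyl)oxy]propyl}-7-methoxy-2,3-dihydrobenzofuran-3-yl]methanol | COc1cc([C@H]2Oc3c(OC)cc([C@@H](O[Si](CC)(CC)CC)[C@@H](CO)c4ccc(OCc5ccccc5)c(OC)c4)cc3[C@@H]2CO)ccc1OCc1ccccc1
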